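The pitfall is to read the two capture constants, 2300 M⁻¹ h⁻¹ and 2400 M⁻¹ h⁻¹, as an even race, because their ratio is 0.958.

common to all: solid substrate 0.050 M; time 8.0 h
- maple: first nucleophile 0.0250 M; second nucleophile 0.0400 M (fed, over 6.0 h); all else is in the flask from the start; the feed brings no volume worth counting
- larch: first nucleophile 0.0250 M; second nucleophile 0.0400 M; everything together at the start
- ash: first nucleophile 0.0250 M (fed, over 6.0 h); second nucleophile 0.0400 M; all else is in the flask from the start; the feed brings no volume worth counting

    crystals ⇌ target, rate k1*(cs1 - [target]) while solid is left; crystals form when [target] > cs1 (cs1 = 5.5 mM, k1 = 74 h⁻¹)
    first nucleophile ⇌ dormant form (K2 = 2.9, k2 = 2.3 h⁻¹)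
    intermediate → solvolysis product (k3 = 3.7 h⁻¹)
    starting material → intermediate (k4 = 5.7 h⁻¹)
    second nucleophile + intermediate → other capture product (k5 = 2400 M⁻¹ h⁻¹)
    first nucleophile + intermediate → target (k6 = 2300 M⁻¹ h⁻¹)
    solid substrate ⇌ starting material, rate k7*(cs7 - [starting material]) while solid is left; crystals form when [starting material] > cs7 (cs7 = 47 mM, k7 = 0.19 h⁻¹)

- for target the crystals are counted in
- as a solid, counted per litre of solution: solid substrate, crystals
- at the start none of the solid substrate is in solution
- run time (maple): 8.0 h

* which flask leads in amount of target, in percent of the solid substrate charged ("all alike" within 1.5 percentage points) (maple / larch / ash / all alike)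
* how much target is there at the end, in percent of the solid substrate charged: maple
* how much target is there at the end, in percent of the solid substrate charged: larch
* how much target is there at the end, in percent of the solid substrate charged: ash

Follow one molecule of intermediate. Its exits are target, other capture product and solvolysis product. The solid supplies intermediate at about 8.64 mM h⁻¹, so it lasts about 5.79 h. In maple the first nucleophile and its dormant form relax with a half-life of 0.224 h, shorter than that supply time. The two forms can therefore be treated as one equilibrated pool, with a free fraction of 0.256.

The givens then fold into one selectivity factor, the target capture constant divided by the other capture constant and by one plus the dormancy constant: 0.246. A pool molecule competes like a quarter of a second nucleophile molecule.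

My reckoning takes larch first. Solvolysis starts at 3.85% of the other capture rate, but that share grows as second nucleophile falls, and this first pass leaves solvolysis out. The fraction of pool left then equals the fraction of second nucleophile left, raised to the power of the factor. The balance leaves 15.0 mM of pool and second nucleophile together. A remainder of 2.50 mM of second nucleophile leaves 12.6 mM of pool, and their sum of 15.1 mM is close enough. With solvolysis left out, larch thus gets 24.7% target. That figure leans high, because at the reckoned remainder solvolysis stands at 61.7% of the other capture rate.

One number is not enough for maple, where second nucleophile enters at 6.67 mM h⁻¹, slower than the supply. That feed ratio of 0.772 sends at least about 22.8% of the substrate to target and solvolysis together. In ash the pool starts below its larch level, so my order is maple, larch, ash.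

The forecast picks maple, with 32.5% (29% to 36%) for maple, 22.5% (20.5% to 24.5%) for larch, a figure below mine, and 21.5% (18.5% to 24.5%) for ash. Its ground: “Feeding the second nucleophile keeps it scarce while the first is still plentiful”.

The simulation gives 29.4% for maple, 20.8% for larch and 18.1% for ash, so maple leads. Larch ends with 7.12% solvolysis product and 9.9% of its second nucleophile, against my 6.25%. Raised to the factor 0.246, that simulated remainder leaves 56.6% of the pool and gives larch 21.6% target.

The constants used here belong to no real substance; what happens was integrated by code.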